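## Retrosynthetic overview

1. Target ⇒ its trideca-O-benzyl ether (hydrogenolysis last). The 3-O-gallate ⇒ an SN2 (Mitsunobu) esterification that inverts a 3β-alcohol with tri-O-benzylgallic acid.
2. 3β-Alcohol ⇒ 4-aryl-flavan-3-one, by hydride delivery anti to the 4β-aryl group.
3. Key C4–C8 bond ⇒ a C4 enolonium (iodine(III)-umpoled silyl enol ether of a flavan-3-one) plus C8–H of penta-O-benzylcatechin. An enol carbon and an electron-rich arene carbon are both nucleophiles; the enol is turned into the electrophile.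
4. Flavan-3-one ⇒ (−)-epigallocatechin (benzylation, oxidation); arene partner ⇒ (+)-catechin (benzylation).
5. No ring is formed in the route. Both chroman units, C2 of the upper unit and C2/C3 of the lower unit come from the two tea catechins; only C4 and then C3 of the upper unit are set.

Assumption: the target is read as epigallocatechin-3-O-gallate-(4β→8)-catechin (upper unit 2R,3R,4R; lower unit 2R,3S), and (−)-epigallocatechin, (+)-catechin and 3,4,5-tris(benzyloxy)benzoic acid are bought.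

## Route

Step 1
Reactants: 1 (−)-epigallocatechin
Product: 2 (2R,3R)-5,7-bis(benzyloxy)-2-[3,4,5-tris(benzyloxy)phenyl]chroman-3-ol
Conditions: BnBr (5.5 equiv), K2CO3, DMF, −10 °C → rt, Ar
Reagents that add atoms: benzyl bromide, BrCc1ccccc1
Why: Williamson O-benzylation with K2CO3 alkylates only the five phenols and leaves the secondary 3-OH and both stereocentres untouched.

Step 2
Reactants: 2 (2R,3R)-5,7-bis(benzyloxy)-2-[3,4,5-tris(benzyloxy)phenyl]chroman-3-ol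
Product: 3 (2R)-5,7-bis(benzyloxy)-2-[3,4,5-tris(benzyloxy)phenyl]chroman-3-one
Conditions: Dess–Martin periodinane, wet CH2Cl2, rt
Reagents that add atoms: none
Why: Dess–Martin oxidation of the secondary alcohol runs under near-neutral conditions, so the C2 centre next to the new ketone is not enolised (the established flavan-3-ol → flavan-3-one protocol).

Step 3
Reactants: 4 (+)-catechin
Product: 5 (2R,3S)-3,5,7-tris(benzyloxy)-2-[3,4-bis(benzyloxy)phenyl]chromane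
Conditions: NaH (6 equiv), BnBr (6 equiv), DMF, 0 °C → rt
Reagents that add atoms: benzyl bromide, BrCc1ccccc1
Why: Williamson etherification with NaH benzylates the four phenols and the secondary 3-OH in one operation without touching C2 or C3, leaving C8–H as the most nucleophilic and least hindered arene position.

Step 4
Reactants: 3 (2R)-5,7-bis(benzyloxy)-2-[3,4,5-tris(benzyloxy)phenyl]chroman-3-one; 5 (2R,3S)-3,5,7-tris(benzyloxy)-2-[3,4-bis(benzyloxy)phenyl]chromane (2.5 equiv, excess recovered)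
Product: 8 (2R,4R)-4-[(2R,3S)-3,5,7-tris(benzyloxy)-2-[3,4-bis(benzyloxy)phenyl]chroman-8-yl]-5,7-bis(benzyloxy)-2-[3,4,5-tris(benzyloxy)phenyl]chroman-3-one, via TMS enol ether 6 (not isolated), via O-iodanyl enolonium 7 (not isolated)
Conditions: TMSOTf, Et3N, CH2Cl2, 0 °C; cannulate into PhI(OAc)2, BF3·OEt2 (activator, 3 equiv), CH2Cl2, −78 °C, 10 min; then 5, −78 → −40 °C; NaHCO3 quench, crude 8 used at once
Reagents that add atoms: none
Why: Proposed new method: soft enolisation gives the A-ring-conjugated Δ3,4 silyl enol ether 6, PhI(OAc)2/BF3 turns it into the O-iodanyl enolonium 7 whose C4 (normally the nucleophilic enol carbon, here an α-keto cation equivalent further stabilised by the 5,7-dibenzyloxyarene) is attacked by the nucleophilic C8 of 5 with loss of PhI, the arene entering quasi-axially anti to the C2 aryl group (also the thermodynamically preferred 2,4-trans ketone, because the 4-aryl avoids peri strain with 5-OBn), which sets C4 as R; closest known reaction type is the hypervalent-iodine enolonium α-arylation of silyl enol ethers with electron-rich (hetero)arenes.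

Step 5
Reactants: 8 (2R,4R)-4-[(2R,3S)-3,5,7-tris(benzyloxy)-2-[3,4-bis(benzyloxy)phenyl]chroman-8-yl]-5,7-bis(benzyloxy)-2-[3,4,5-tris(benzyloxy)phenyl]chroman-3-one
Product: 9 (2R,3S,4R)-4-[(2R,3S)-3,5,7-tris(benzyloxy)-2-[3,4-bis(benzyloxy)phenyl]chroman-8-yl]-5,7-bis(benzyloxy)-2-[3,4,5-tris(benzyloxy)phenyl]chroman-3-ol
Conditions: NaBH4, CeCl3·7H2O, THF/MeOH, −78 °C
Reagents that add atoms: none
Why: Substrate-controlled Luche-type borohydride reduction in which hydride adds axially to C3 from the α-face, anti to the quasi-axial 4β-aryl group, giving the equatorial 3β-alcohol (3S) fast enough at −78 °C that the enolisable C2 and C4 centres are not scrambled.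

Step 6
Reactants: 9 (2R,3S,4R)-4-[(2R,3S)-3,5,7-tris(benzyloxy)-2-[3,4-bis(benzyloxy)phenyl]chroman-8-yl]-5,7-bis(benzyloxy)-2-[3,4,5-tris(benzyloxy)phenyl]chroman-3-ol; 10 3,4,5-tris(benzyloxy)benzoic acid (1.5 equiv)
Product: 11 (2R,3R,4R)-4-[(2R,3S)-3,5,7-tris(benzyloxy)-2-[3,4-bis(benzyloxy)phenyl]chroman-8-yl]-5,7-bis(benzyloxy)-2-[3,4,5-tris(benzyloxy)phenyl]chroman-3-yl 3,4,5-tris(benzyloxy)benzoate
Conditions: PPh3, DIAD, toluene, 0 °C → rt
Reagents that add atoms: none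
Why: Mitsunobu esterification in which the gallate carboxylate displaces the alkoxyphosphonium of the equatorial 3β-OH by SN2 from the open α-face, inverting C3 to R (2,3-cis-3,4-trans) while installing the ester, the 4-aryl-locked half-chair offering no anti-periplanar H or aryl group for elimination or phenonium participation.

Step 7
Reactants: 11 (2R,3R,4R)-4-[(2R,3S)-3,5,7-tris(benzyloxy)-2-[3,4-bis(benzyloxy)phenyl]chroman-8-yl]-5,7-bis(benzyloxy)-2-[3,4,5-tris(benzyloxy)phenyl]chroman-3-yl 3,4,5-tris(benzyloxy)benzoate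
Product: 12 epigallocatechin-3-O-gallate-(4β→8)-catechin (CNP0129434.1)
Conditions: H2 (1 atm), Pd(OH)2/C, THF/MeOH/H2O, rt
Reagents that add atoms: none
Why: Pd-catalysed hydrogenolysis cleaves all thirteen benzyl ethers (twelve aryl, one alkyl) as toluene and leaves the ester, the interflavan bond and all five stereocentres intact.

## Compound list

1 | (−)-epigallocatechin, (2R,3R)-2-(3,4,5-trihydroxyphenyl)chromane-3,5,7-triol | O[C@@H]1Cc2c(O)cc(O)cc2O[C@@H]1c1cc(O)c(O)c(O)c1 | starting material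

2 | (2R,3R)-5,7-bis(benzyloxy)-2-[3,4,5-tris(benzyloxy)phenyl]chroman-3-ol | O[C@@H]1Cc2c(OCc4ccccc4)cc(OCc4ccccc4)cc2O[C@@H]1c1cc(OCc4ccccc4)c(OCc4ccccc4)c(OCc4ccccc4)c1 | intermediate

3 | (2R)-5,7-bis(benzyloxy)-2-[3,4,5-tris(benzyloxy)phenyl]chroman-3-one | O=C1Cc2c(OCc4ccccc4)cc(OCc4ccccc4)cc2O[C@@H]1c1cc(OCc4ccccc4)c(OCc4ccccc4)c(OCc4ccccc4)c1 | intermediate

4 | (+)-catechin, (2R,3S)-2-(3,4-dihydroxyphenyl)chromane-3,5,7-triol | O[C@H]1Cc2c(O)cc(O)cc2O[C@@H]1c1ccc(O)c(O)c1 | starting material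

5 | penta-O-benzylcatechin, (2R,3S)-3,5,7-tris(benzyloxy)-2-[3,4-bis(benzyloxy)phenyl]chromane | C(c4ccccc4)O[C@H]1Cc2c(OCc4ccccc4)cc(OCc4ccccc4)cc2O[C@@H]1c1ccc(OCc4ccccc4)c(OCc4ccccc4)c1 | intermediate

6 | TMS enol ether of 3 (not isolated), [(2R)-5,7-bis(benzyloxy)-2-[3,4,5-tris(benzyloxy)phenyl]-2H-chromen-3-yl]oxy-trimethylsilane | C[Si](C)(C)OC1=Cc2c(OCc4ccccc4)cc(OCc4ccccc4)cc2O[C@@H]1c1cc(OCc4ccccc4)c(OCc4ccccc4)c(OCc4ccccc4)c1 | intermediate

7 | O-iodanyl enolonium (not isolated), acetoxy(phenyl)-λ3-iodanyl (2R)-5,7-bis(benzyloxy)-2-[3,4,5-tris(benzyloxy)phenyl]-2H-chromen-3-yl ether | CC(=O)OI(c4ccccc4)OC1=Cc2c(OCc4ccccc4)cc(OCc4ccccc4)cc2O[C@@H]1c1cc(OCc4ccccc4)c(OCc4ccccc4)c(OCc4ccccc4)c1 | intermediate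

8 | (2R,4R)-4-[(2R,3S)-penta-O-benzylcatechin-8-yl]-5,7-bis(benzyloxy)-2-[3,4,5-tris(benzyloxy)phenyl]chroman-3-one (2,4-trans) | O=C1[C@@H](c2c(OCc4ccccc4)cc(OCc4ccccc4)c3c2O[C@H](c2ccc(OCc4ccccc4)c(OCc4ccccc4)c2)[C@@H](OCc4ccccc4)C3)c2c(OCc4ccccc4)cc(OCc4ccccc4)cc2O[C@@H]1c1cc(OCc4ccccc4)c(OCc4ccccc4)c(OCc4ccccc4)c1 | intermediate

9 | (2R,3S,4R)-4-[(2R,3S)-penta-O-benzylcatechin-8-yl]-5,7-bis(benzyloxy)-2-[3,4,5-tris(benzyloxy)phenyl]chroman-3-ol (2,3-trans-3,4-cis, 3β-OH) | O[C@H]1[C@@H](c2c(OCc4ccccc4)cc(OCc4ccccc4)c3c2O[C@H](c2ccc(OCc4ccccc4)c(OCc4ccccc4)c2)[C@@H](OCc4ccccc4)C3)c2c(OCc4ccccc4)cc(OCc4ccccc4)cc2O[C@@H]1c1cc(OCc4ccccc4)c(OCc4ccccc4)c(OCc4ccccc4)c1 | intermediate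

10 | 3,4,5-tris(benzyloxy)benzoic acid | OC(=O)c1cc(OCc4ccccc4)c(OCc4ccccc4)c(OCc4ccccc4)c1 | starting material

11 | trideca-O-benzyl target, (2R,3R,4R)-4-[(2R,3S)-penta-O-benzylcatechin-8-yl]-5,7-bis(benzyloxy)-2-[3,4,5-tris(benzyloxy)phenyl]chroman-3-yl 3,4,5-tris(benzyloxy)benzoate | O=C(O[C@@H]1[C@@H](c2c(OCc4ccccc4)cc(OCc4ccccc4)c3c2O[C@H](c2ccc(OCc4ccccc4)c(OCc4ccccc4)c2)[C@@H](OCc4ccccc4)C3)c2c(OCc4ccccc4)cc(OCc4ccccc4)cc2O[C@@H]1c1cc(OCc4ccccc4)c(OCc4ccccc4)c(OCc4ccccc4)c1)c1cc(OCc4ccccc4)c(OCc4ccccc4)c(OCc4ccccc4)c1 | intermediate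

12 | epigallocatechin-3-O-gallate-(4β→8)-catechin, (2R,3R,4R)-4-[(2R,3S)-2-(3,4-dihydroxyphenyl)-3,5,7-trihydroxychroman-8-yl]-5,7-dihydroxy-2-(3,4,5-trihydroxyphenyl)chroman-3-yl 3,4,5-trihydroxybenzoate | O=C(O[C@@H]1[C@@H](c2c(O)cc(O)c3c2O[C@H](c2ccc(O)c(O)c2)[C@@H](O)C3)c2c(O)cc(O)cc2O[C@@H]1c1cc(O)c(O)c(O)c1)c1cc(O)c(O)c(O)c1 | target

## Step count and risks

Total steps: 7. Longest linear sequence: 6 (steps 1, 2, 4, 5, 6, 7).

Three steps most likely to fail:

Step 4 (enolonium arylation). The cationic intermediate can lose H-2 to give a 3-hydroxyflavylium, which would erase the C2 centre. It can also be captured at oxygen, or by C6 of 5. The fallback moves the polarity reversal from the enol to the arene; it sets out from 5 (with 3) and comes back at 8. NBS in CH2Cl2 at −78 °C brominates 5 at C8 to give (2R,3S)-8-bromo-3,5,7-tris(benzyloxy)-2-[3,4-bis(benzyloxy)phenyl]chromane F1. Pd-catalysed enolate α-arylation of ketone 3 with the aryl bromide as aryl-cation equivalent (Pd2(dba)3, XPhos, K3PO4, toluene, 80 °C) then forms the same C4–C8 bond. The C4-arylated product equilibrates through its enol to the 2,4-trans ketone 8.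

Step 6 (invertive galloylation). The weakly acidic, bulky gallic acid may react through an acyloxyphosphonium pathway and give the retention ester, or not react at the congested carbinol. The fallback separates inversion from galloylation; it sets out from 9 and comes back at 11. Mitsunobu reaction with the more acidic 4-nitrobenzoic acid (PPh3, DIAD, toluene) gives the inverted (2R,3R,4R)-3-O-(4-nitrobenzoyl) deca-O-benzyl dimer F2. Methanolysis (K2CO3, MeOH/THF) gives the (2R,3R,4R)-3α-alcohol F3. Steglich acylation with 10 (DCC, DMAP, CH2Cl2) then installs the gallate with retention to give 11.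

Step 1 (perbenzylation of epigallocatechin). The pyrogallol ring oxidises easily under base and C-benzylation of the A-ring competes. The fallback sets out from purchased (−)-epigallocatechin gallate F4 and comes back at 2. BnBr/K2CO3 in DMF gives octa-O-benzyl-epigallocatechin gallate F5, in which the 3-position is already blocked. Saponification (KOH, THF/MeOH/H2O, then acidification) gives 2, and the acid released is 10, which serves step 6.

## Further compounds

F1 | step 4 | (2R,3S)-8-bromo-3,5,7-tris(benzyloxy)-2-[3,4-bis(benzyloxy)phenyl]chromane | C(c4ccccc4)O[C@H]1Cc2c(OCc4ccccc4)cc(OCc4ccccc4)c(Br)c2O[C@@H]1c1ccc(OCc4ccccc4)c(OCc4ccccc4)c1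

F2 | step 6 | (2R,3R,4R)-4-[(2R,3S)-penta-O-benzylcatechin-8-yl]-5,7-bis(benzyloxy)-2-[3,4,5-tris(benzyloxy)phenyl]chroman-3-yl 4-nitrobenzoate | O=C(O[C@@H]1[C@@H](c2c(OCc4ccccc4)cc(OCc4ccccc4)c3c2O[C@H](c2ccc(OCc4ccccc4)c(OCc4ccccc4)c2)[C@@H](OCc4ccccc4)C3)c2c(OCc4ccccc4)cc(OCc4ccccc4)cc2O[C@@H]1c1cc(OCc4ccccc4)c(OCc4ccccc4)c(OCc4ccccc4)c1)c1ccc(cc1)[N+](=O)[O-]

F3 | step 6 | (2R,3R,4R)-4-[(2R,3S)-penta-O-benzylcatechin-8-yl]-5,7-bis(benzyloxy)-2-[3,4,5-tris(benzyloxy)phenyl]chroman-3-ol (3α-OH) | O[C@@H]1[C@@H](c2c(OCc4ccccc4)cc(OCc4ccccc4)c3c2O[C@H](c2ccc(OCc4ccccc4)c(OCc4ccccc4)c2)[C@@H](OCc4ccccc4)C3)c2c(OCc4ccccc4)cc(OCc4ccccc4)cc2O[C@@H]1c1cc(OCc4ccccc4)c(OCc4ccccc4)c(OCc4ccccc4)c1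

F4 | step 1 | (−)-epigallocatechin gallate (purchased) | O=C(O[C@@H]1Cc2c(O)cc(O)cc2O[C@@H]1c1cc(O)c(O)c(O)c1)c1cc(O)c(O)c(O)c1

F5 | step 1 | octa-O-benzyl-epigallocatechin gallate, (2R,3R)-5,7-bis(benzyloxy)-2-[3,4,5-tris(benzyloxy)phenyl]chroman-3-yl 3,4,5-tris(benzyloxy)benzoate | O=C(O[C@@H]1Cc2c(OCc4ccccc4)cc(OCc4ccccc4)cc2O[C@@H]1c1cc(OCc4ccccc4)c(OCc4ccccc4)c(OCc4ccccc4)c1)c1cc(OCc4ccccc4)c(OCc4ccccc4)c(OCc4ccccc4)c1
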